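With C1 carrying the C7 hydroxymethyl group, C2 a bromine, C3 and C4 the hydroxyls, and C5 and C6 the other bromines, the route cuts the benzene core into three alkynes, C1≡C2, C3≡C4 and C5≡C6. One ruthenium-catalysed [2+2+2] cyclotrimerization forms C1–C6, C2–C3 and C4–C5, closing the benzene ring and a temporary five-membered 2,1-oxasilole ring (Si, O, C7, C1, C6). It exploits the fully substituted C1–C6 ring: each substituent arrives on its own alkyne carbon, with silicon at C6 and boron at C3/C4 standing in for bromine and hydroxyl. The precursor is the Si–O-linked bis(bromoalkyne) BrC≡C–SiMe2–O–CH2–C≡CBr, combined with bis(pinacolatoboryl)ethyne.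

Key step: step 4

Remark: the target has no stereogenic element, so it is achiral and no step needs stereocontrol; should a benzoxasilole open to its silanol on aqueous work-up, that form is taken as equivalent, since it undergoes the same downstream chemistry.

Step 1
Reactants: 1 propargyl alcohol (prop-2-yn-1-ol); 2 dichlorodimethylsilane; 3 ethynylmagnesium bromide
Product: 5 ethynyl(dimethyl)(prop-2-yn-1-yloxy)silane, via chloro(dimethyl)(prop-2-yn-1-yloxy)silane 4 (not isolated)
Conditions: 2 (5 equiv), Et3N (1.1 equiv), Et2O, 0 °C; filter under Ar, evaporate excess 2; then 3 (1.0 equiv, THF), −40 → 0 °C; pentane/dioxane, filter, distil (no aqueous work-up)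
Reagents that add atoms: none
Why: Silylation of the alcohol by a dichlorosilane in excess, then nucleophilic substitution at silicon by an alkynyl Grignard reagent, should work because the chlorosilyl ether 4 is non-volatile (surplus 2 is simply evaporated), Si–Cl reacts with the acetylide far faster than Si–O, and low temperature with the Grignard as limiting reagent suppresses acetylide exchange with the propargylic C–H.

Step 2
Reactants: 5 ethynyl(dimethyl)(prop-2-yn-1-yloxy)silane
Product: 6 (bromoethynyl)[(3-bromoprop-2-yn-1-yl)oxy]dimethylsilane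
Conditions: NBS (2.1 equiv), AgNO3 (5 mol %), dry acetone, 0 °C → rt, dark; pentane, filtration through neutral alumina; used promptly
Reagents that add atoms: N-bromosuccinimide, O=C1CCC(=O)N1Br
Why: Silver-catalysed electrophilic bromination of terminal alkynes through silver acetylides is established for both propargylic ethers and terminal silylacetylenes and should be much faster at C(sp)–H than at C(sp)–Si, while the non-aqueous work-up spares the Si–O bond.

Step 3
Reactants: 7 trichloroethylene; 8 2-isopropoxy-4,4,5,5-tetramethyl-1,3,2-dioxaborolane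
Product: 11 bis(pinacolatoboryl)ethyne, via dilithium acetylide 9 (not isolated), via dilithium ethynediylbis(isopropoxyborate) 10 (not isolated)
Conditions: n-BuLi (3 equiv), Et2O, −78 °C → rt; 8 (2 equiv), THF, −78 °C; HCl·Et2O (2 equiv), −78 °C → rt; filter, recrystallise (hexane)
Reagents that add atoms: none
Why: This is the standard alkynylboronate synthesis from a lithium acetylide and an alkoxyboronate: dilithium acetylide from trichloroethylene (deprotonation, LiCl elimination, two Cl/Li exchanges) adds twice to the borate ester, and anhydrous HCl collapses the ate complex with loss of isopropanol.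

Step 4
Reactants: 6 (bromoethynyl)[(3-bromoprop-2-yn-1-yl)oxy]dimethylsilane; 11 bis(pinacolatoboryl)ethyne
Product: 12 4,7-dibromo-1,1-dimethyl-5,6-bis(4,4,5,5-tetramethyl-1,3,2-dioxaborolan-2-yl)-1,3-dihydro-2,1-benzoxasilole
Conditions: Cp*RuCl(cod) (10 mol %), 11 (2.5 equiv), ClCH2CH2Cl, 40 °C, Ar, 6 added by syringe pump over 6 h
Reagents that add atoms: none
Why: Proposed new method: loss of cod from Cp*RuCl(cod) should let the Cp*RuCl fragment bind both bromoalkynes of 6 and undergo oxidative cyclization to a ruthenacyclopentadiene (ruthenacyclopentatriene in its biscarbenoid form) with the bromine-bearing carbons C2 and C5 on ruthenium and C1–C6 joined, after which coordination and insertion of 11 (C2–C3) and reductive elimination (C4–C5) release arene 12 and the Ru(II) fragment. The closest known reaction type is the Cp*RuCl-catalysed [2+2+2] cycloaddition of tethered α,ω-diynes, including halogen-terminated and temporarily tethered ones, with alkynylboronates; what is unproven is the combination of two C(sp)–Br termini, a Si–O tether carrying an alkynylsilane and a diborylalkyne to give a hexasubstituted benzene. The oxasilole ring closes in the oxidative cyclization, as the tether-enforced coupling of the two tethered alkyne carbons (C1–C6) at the metal, and the benzene ring closes by insertion of the third alkyne into the metallacycle followed by reductive elimination (a formal [4+2] of the metallacycle with 11). No stereocentre is created. Cross- over homo-coupling is secured by the intramolecular first step, slow addition of 6 into excess 11 and the reluctance of bulky 11 to trimerize, and regiochemistry is fixed by the tether and by the symmetry of 11. Ru(II) is chosen because it is the catalyst class known to carry haloalkyne termini through metallacycle formation faster than C(sp)–Br oxidative addition, which Co(I) or Rh(I) would be more prone to.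

Step 5
Reactants: 12 4,7-dibromo-1,1-dimethyl-5,6-bis(4,4,5,5-tetramethyl-1,3,2-dioxaborolan-2-yl)-1,3-dihydro-2,1-benzoxasilole
Product: 14 4,7-dibromo-1,1-dimethyl-1,3-dihydro-2,1-benzoxasilole-5,6-diol, via bis(boryloxy)benzoxasilole 13 (not isolated)
Conditions: Me3NO (anhydrous, 3 equiv), THF, rt → 50 °C; then pH 6 phosphate buffer, EtOAc
Reagents that add atoms: trimethylamine N-oxide, C[N+](C)(C)[O-]
Why: Amine N-oxide oxidation of arylboronic esters (O attack at boron, 1,2-aryl shift from B to O with loss of Me3N, then hydrolysis of the aryl–O–B bonds) runs under neutral anhydrous conditions that should leave the Si–C(aryl) bond, the Si–O bond and the aryl bromides intact, whereas alkaline peroxide or perborate would risk Tamao-type C–Si oxidation and protodeboronation.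

Step 6
Reactants: 14 4,7-dibromo-1,1-dimethyl-1,3-dihydro-2,1-benzoxasilole-5,6-diol
Product: 16 2,3,6-tribromo-4,5-dihydroxybenzyl alcohol (target), via bromosilyl ether 15 (not isolated)
Conditions: Br2 (1.0 equiv), CH2Cl2, −78 → 0 °C; then aq. Na2S2O3/NaHCO3, THF–H2O, 0 °C (no alcohol solvents)
Reagents that add atoms: bromine, BrBr
Why: Electrophilic ipso-bromodesilylation should occur at C6, which is para to the C3 hydroxyl and passes through a β-silyl-stabilised arenium ion, so bromine replaces silicon at exactly that carbon, and the bromosilyl ether 15 is then hydrolysed at Si–O on buffered aqueous work-up to free the benzylic alcohol.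

Compound list
1 | propargyl alcohol (prop-2-yn-1-ol) | C#CCO | starting material
2 | dichlorodimethylsilane | C[Si](C)(Cl)Cl | starting material
3 | ethynylmagnesium bromide | C#C[Mg]Br | starting material
4 | chloro(dimethyl)(prop-2-yn-1-yloxy)silane | C[Si](C)(Cl)OCC#C | intermediate
5 | ethynyl(dimethyl)(prop-2-yn-1-yloxy)silane | C#C[Si](C)(C)OCC#C | intermediate
6 | (bromoethynyl)[(3-bromoprop-2-yn-1-yl)oxy]dimethylsilane | BrC#CCO[Si](C)(C)C#CBr | intermediate
7 | trichloroethylene | ClC=C(Cl)Cl | starting material
8 | 2-isopropoxy-4,4,5,5-tetramethyl-1,3,2-dioxaborolane | CC(C)OB1OC(C)(C)C(C)(C)O1 | starting material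
9 | dilithium acetylide | [Li]C#C[Li] | intermediate
10 | dilithium ethyne-1,2-diylbis[isopropoxy(pinacolato)borate] | [Li+].[Li+].CC(C)O[B-]1(OC(C)(C)C(C)(C)O1)C#C[B-]1(OC(C)C)OC(C)(C)C(C)(C)O1 | intermediate
11 | bis(pinacolatoboryl)ethyne | CC1(C)OB(OC1(C)C)C#CB1OC(C)(C)C(C)(C)O1 | intermediate
12 | 4,7-dibromo-1,1-dimethyl-5,6-bis(4,4,5,5-tetramethyl-1,3,2-dioxaborolan-2-yl)-1,3-dihydro-2,1-benzoxasilole | C[Si]1(C)OCc2c(Br)c(B3OC(C)(C)C(C)(C)O3)c(B3OC(C)(C)C(C)(C)O3)c(Br)c21 | intermediate
13 | 4,7-dibromo-1,1-dimethyl-5,6-bis[(4,4,5,5-tetramethyl-1,3,2-dioxaborolan-2-yl)oxy]-1,3-dihydro-2,1-benzoxasilole | C[Si]1(C)OCc2c(Br)c(OB3OC(C)(C)C(C)(C)O3)c(OB3OC(C)(C)C(C)(C)O3)c(Br)c21 | intermediate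
14 | 4,7-dibromo-1,1-dimethyl-1,3-dihydro-2,1-benzoxasilole-5,6-diol | C[Si]1(C)OCc2c(Br)c(O)c(O)c(Br)c21 | intermediate
15 | bromo(dimethyl)[(2,3,6-tribromo-4,5-dihydroxybenzyl)oxy]silane | C[Si](C)(Br)OCc1c(Br)c(O)c(O)c(Br)c1Br | intermediate
16 | 2,3,6-tribromo-4,5-dihydroxybenzyl alcohol (CNP0366705.0, achiral) | OCc1c(Br)c(O)c(O)c(Br)c1Br | target

Total step count: 6. Longest linear sequence: 5 steps (1, 2, 4, 5, 6); step 3 is a convergent branch.

Steps most likely to fail

Step 4 (the step carrying the new-method label). Insertion of ruthenium into a C(sp)–Br bond, or self-coupling of the diyne, may outpace uptake of the crowded diborylalkyne, so that the hexasubstituted arene does not form. The fallback uses known chemistry, sets out from 5 (with 11) and returns at 16. The halogen-free diyne 5 is co-cyclized with 11 under CpCo(CO)2 catalysis (toluene, reflux, hν), the established cobalt [2+2+2] of tethered terminal diynes with alkynylboronates, to give 1,1-dimethyl-5,6-bis(pinacolatoboryl)-1,3-dihydro-2,1-benzoxasilole F1. Me3NO as in step 5 should give, through 1,1-dimethyl-5,6-bis[(pinacolatoboryl)oxy]-1,3-dihydro-2,1-benzoxasilole F2, the catechol 1,1-dimethyl-1,3-dihydro-2,1-benzoxasilole-5,6-diol F3. Br2 (3 equiv, NaOAc, AcOH–CH2Cl2, 0 °C) should then brominate C2 and C5 ortho to the hydroxyls by ordinary electrophilic aromatic substitution and C6 by ipso-desilylation, passing through 15, and the buffered hydrolysis of step 6 delivers 16.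

Step 6. Bromine may oxidize the catechol, attack ipso at C1 (para to the C4 hydroxyl) with loss of the C7 unit, or the benzylic carbon may solvolyse through a para-quinone methide. The fallback separates silicon removal from C–Br formation, sets out from 14 and returns at 16. Fluoride-promoted protodesilylation (TBAF, wet THF, rt → 50 °C) should give 2,5-dibromo-3,4-dihydroxybenzyl alcohol F4. Its only free ring position, C6, para to the C3 hydroxyl, is then brominated with the mild, non-oxidizing tribromide Bu4NBr3 (1.0 equiv, CH2Cl2–THF, 0 °C, NaHCO3 work-up) to give 16.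

Step 2. Silver- or nucleophile-assisted cleavage of the Si–C(sp) or Si–O bond may compete during the double bromination of the labile silyl ether. The fallback places one bromine before silicon is introduced and the other without silver, sets out from 1 and returns at 6. Propargyl alcohol 1 is brominated on the free alcohol (NBS, cat. AgNO3, acetone) to 3-bromoprop-2-yn-1-ol F5. F5 is silylated with excess 2/Et3N as in step 1 to chloro[(3-bromoprop-2-yn-1-yl)oxy]dimethylsilane F6, used in situ. Reaction with 3 at −40 °C gives [(3-bromoprop-2-yn-1-yl)oxy](ethynyl)dimethylsilane F7. The single remaining terminus is then deprotonated (LiHMDS, THF, −78 °C) and the lithium acetylide quenched with NBS to give 6.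

Further compounds
F1 | step 4 | 1,1-dimethyl-5,6-bis(4,4,5,5-tetramethyl-1,3,2-dioxaborolan-2-yl)-1,3-dihydro-2,1-benzoxasilole | C[Si]1(C)OCc2cc(B3OC(C)(C)C(C)(C)O3)c(B3OC(C)(C)C(C)(C)O3)cc21
F2 | step 4 | 1,1-dimethyl-5,6-bis[(4,4,5,5-tetramethyl-1,3,2-dioxaborolan-2-yl)oxy]-1,3-dihydro-2,1-benzoxasilole | C[Si]1(C)OCc2cc(OB3OC(C)(C)C(C)(C)O3)c(OB3OC(C)(C)C(C)(C)O3)cc21
F3 | step 4 | 1,1-dimethyl-1,3-dihydro-2,1-benzoxasilole-5,6-diol | C[Si]1(C)OCc2cc(O)c(O)cc21
F4 | step 6 | 2,5-dibromo-3,4-dihydroxybenzyl alcohol | OCc1cc(Br)c(O)c(O)c1Br
F5 | step 2 | 3-bromoprop-2-yn-1-ol | OCC#CBr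
F6 | step 2 | chloro[(3-bromoprop-2-yn-1-yl)oxy]dimethylsilane | C[Si](C)(Cl)OCC#CBr
F7 | step 2 | [(3-bromoprop-2-yn-1-yl)oxy](ethynyl)dimethylsilane | C#C[Si](C)(C)OCC#CBr
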